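The runs were generated by integration with constants of no real substance, and the scatter is random.

Start with the easy reading: in the autumn flask, the very flask you are asked about, product lies flat from 1.50 h to 20.0 h, and the spread of its readings is about the scatter of 0.5 percentage points.

common to all: substrate 20 mM
- autumn: free enzyme 6 µM; temperature 20 °C; the very flask that is asked about, followed so far
- noon: free enzyme 3 µM; temperature 15 °C; run made earlier
- flask: free enzyme 6.0 µM; temperature 20 °C; time 25 h

- autumn (time / h: product / %): 1.50: 46.9; 2.50: 47.2; 4.00: 47.4; 6.00: 46.7; 8.00: 47.8; 12.0: 47.6; 20.0: 47.3
- noon (time / min: product / %): 5.00: 4.9; 8.00: 8.4; 12.0: 11.5; 15.0: 13.9; 25.0: 19.8; 40.0: 25.4; 60.0: 28.8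

(standard deviation of a reading: 0.5 percentage points)

- birch: at 25 h add substrate, 50.0% of the amount charged, then wait 25 h
- cedar: at 25 h raise the temperature by 25 K, then wait 25 h
- elm: at 25 h add free enzyme, 100% of the amount charged, then wait 25 h
- maple: change nothing and wait 25 h more

- additions leave the volume as it is
- the earlier runs were read with a standard deviation of 0.5 percentage points
- a reading or a percentage of product counts all its forms, free or not

- product, in percent of the substrate first charged, at 25 h
- the option that brings most further product ("none" if no option brings more than 2 percentage points) (birch / cedar / elm / maple / none)
- product present, in percent of the substrate first charged, after birch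
- product present, in percent of the substrate first charged, after maple

The mean of the autumn readings is my estimate for the flask at 25 h:

47.3%

Divide that product by the free enzyme charged and you have the yield per enzyme, the product made per enzyme charged before conversion stops (the total turnover number):

1580

But this number means something only if the enzyme has stopped, and a flat line could equally be an equilibrium. The noon run offers a test. It starts at 0.588 h⁻¹ of the charge and ends at 0.102 h⁻¹. A straight line of rate against product then reaches zero at

32.3%

So the noon flask, with half the enzyme, is heading for a stop below the autumn plateau, as a stopped enzyme should. The objection is that noon is also colder, so dose and temperature are mixed. Its yield per enzyme reads 2150, which is 1.37 times the autumn value, so the yield read in one of these two runs does not carry over to the other. For the asked flask that does no harm, since its yield was read at its own temperature.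

My reckoning is therefore this: waiting, heat and more substrate act on a stopped enzyme and bring nothing, while elm's fresh dose, by the yield, should bring about 47.3% of product, and the 52.7% of the substrate that I reckon remains is more than that. The doubt is that the yield was read at the charged [substrate], and the fresh dose meets less.

The forecast gives 47.3% (range 46.9% to 47.8%), 47.4% after birch, 47.3% after maple, and elm as best, on these grounds: “So I expect a dead enzyme. More substrate, more heat or more waiting does nothing, while fresh enzyme restarts conversion.”

The flask gives 47.4%, 47.4% after birch, 47.4% after maple, and elm as best.

    free enzyme → unfolded enzyme (k = 5.60 × 10⁻⁵ s⁻¹, Ea = 289 kJ mol⁻¹)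
    free enzyme → spent catalyst A (k = 3.00 × 10⁻⁴ s⁻¹, Ea = 91.0 kJ mol⁻¹)
    substrate + free enzyme → product + free enzyme, rate k3*[substrate]^2*[free enzyme]/(1 + ([substrate]/Kh3)^2) (12.0 mM, k = 17000 M⁻² s⁻¹, Ea = 28.0 kJ mol⁻¹)
    substrate + free enzyme → spent catalyst B (k = 0.0380 M⁻¹ s⁻¹, Ea = 52.0 kJ mol⁻¹)
    crystals ⇌ product, rate k5*(cs5 - [product]) while solid is left; crystals form when [product] > cs5 (solubility = 14.0 mM, k = 0.00990 s⁻¹)
    (constants at 20 °C)

The asked flask holds 0% of its free enzyme at 25.0 h, and its yield stands at 1580 per enzyme. Part of why it stops there lies in two things acting together, the turning of substrate + free enzyme into spent catalyst B and the crowding by [substrate] in the law of the turning into product: without the first it reaches 78.1%, without the second 74.0%. Elm's fresh dose brought 30 points, not 47.3%, and part of the size of that gain lies in the same turning into spent catalyst B: without it elm brings 12 points. Carried to the neighbour charged with 0.0024 mM, the yield gives 18.9% against 19.5%, and to the neighbour with 0.010 mM it gives 78.8% against 70.0%.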